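**Retrosynthetic overview**
1. The C7 aryl ketone is cut to a 7-lithiated benzofuran plus 3-(allyloxy)benzaldehyde 27 (addition, then oxidation); the C5–CH2 bond is cut by Negishi coupling to aryl bromide 13 plus iodide 23. Three fragments of 22, 11 and 12 non-hydrogen atoms are joined in steps 17 and 18.
2. Core 13: resorcinol → 2-bromo-1,3-bis(MOM-oxy)benzene → C–H borylation/oxidation to the para-bromophenol → ortho-prenylation → Shi epoxidation → phenolate 5-exo opening.
3. Side chain 23: Evans deconjugative alkylation sets the stereocentre; a methallyl Grignard coupling completes the chain.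
4. End game: MOM removal, O-methylation of the non-chelated 4-OH, deallylation.
5. Ring order: both benzene rings are bought (resorcinol, 3-bromophenol); the dihydrofuran is the only ring formed (step 7).

Assumption: the oxazolidinone auxiliary and the protecting-group reagents (MOMCl, TBSCl, BnOCH2Cl, allyl bromide) are treated as reagents, not starting materials.

**Fragment A: aryl bromide 13**

Step 1
Reactants: 1 resorcinol
Product: 2 1,3-bis(methoxymethoxy)benzene
Conditions: MOMCl (2.5 equiv), i-Pr2NEt, CH2Cl2, 0 °C → rt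
Reagents that add atoms: chloromethyl methyl ether, COCCl
Why: Williamson-type O-alkylation of both phenols by the reactive α-chloro ether gives the bis-acetal that later directs metalation.

Step 2
Reactants: 2 1,3-bis(methoxymethoxy)benzene
Product: 4 2-bromo-1,3-bis(methoxymethoxy)benzene, via aryllithium 3 (not isolated)
Conditions: n-BuLi, THF, 0 °C; then BrCH2CH2Br, −78 °C → rt
Reagents that add atoms: 1,2-dibromoethane, BrCCBr
Why: Directed ortho-metalation places lithium between the two cooperating OMOM groups, and the aryllithium is brominated by 1,2-dibromoethane with loss of ethene.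

Step 3
Reactants: 4 2-bromo-1,3-bis(methoxymethoxy)benzene
Product: 6 4-bromo-3,5-bis(methoxymethoxy)phenol, via arylboronic pinacol ester 5 (not isolated)
Conditions: B2pin2, [Ir(OMe)(cod)]2 (1.5 mol%), 4,4′-di-tert-butyl-2,2′-bipyridine (3 mol%), THF, 80 °C; then 30% H2O2, aq NaOH, 0 °C
Reagents that add atoms: hydrogen peroxide, OO
Why: Sterically controlled iridium-catalysed C–H borylation occurs only at the one C–H not ortho to a substituent (para to Br), and boronate oxidation gives the phenol.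

Step 4
Reactants: 6 4-bromo-3,5-bis(methoxymethoxy)phenol, 7 1-bromo-3-methylbut-2-ene
Product: 9 4-bromo-3,5-bis(methoxymethoxy)-2-(3-methylbut-2-en-1-yl)phenol, via sodium phenolate 8 (not isolated)
Conditions: NaH, toluene, 0 °C; then 7, rt
Reagents that add atoms: none
Why: Ortho-selective C-alkylation of a sodium phenolate as a tight ion pair in a non-polar solvent; the para position is blocked by bromine and the two ortho sites are equivalent.

Step 5
Reactants: 9 4-bromo-3,5-bis(methoxymethoxy)-2-(3-methylbut-2-en-1-yl)phenol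
Product: 10 [4-bromo-3,5-bis(methoxymethoxy)-2-(3-methylbut-2-en-1-yl)phenoxy](tert-butyl)dimethylsilane
Conditions: TBSCl, imidazole, DMF, rt
Reagents that add atoms: tert-butyldimethylsilyl chloride, CC(C)(C)[Si](C)(C)Cl
Why: Silylation masks the phenol so that it is neither oxidised nor cyclises prematurely during the epoxidation.

Step 6
Reactants: 10 [4-bromo-3,5-bis(methoxymethoxy)-2-(3-methylbut-2-en-1-yl)phenoxy](tert-butyl)dimethylsilane
Product: 11 (4-bromo-2-{[(2R)-3,3-dimethyloxiran-2-yl]methyl}-3,5-bis(methoxymethoxy)phenoxy)(tert-butyl)dimethylsilane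
Conditions: Shi ketone from D-fructose (30 mol%), Oxone (2KHSO5·KHSO4·K2SO4), K2CO3, n-Bu4NHSO4, MeCN/CH2(OMe)2, aq Na2B4O7/Na2EDTA buffer (pH 10.5), 0 °C
Reagents that add atoms: potassium peroxymonosulfate KHSO5 (Oxone), [K+].[O-]S(=O)(=O)OO
Why: Shi asymmetric epoxidation: the chiral dioxirane attacks the trisubstituted alkene through a spiro transition state and gives the (R)-epoxide under catalyst control, while the basic buffer keeps the acetals and silyl ether intact.

Step 7
Reactants: 11 (4-bromo-2-{[(2R)-3,3-dimethyloxiran-2-yl]methyl}-3,5-bis(methoxymethoxy)phenoxy)(tert-butyl)dimethylsilane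
Product: 13 2-[(2S)-5-bromo-4,6-bis(methoxymethoxy)-2,3-dihydro-1-benzofuran-2-yl]propan-2-ol, via tetrabutylammonium phenolate 12 (not isolated)
Conditions: n-Bu4NF, THF, 0 °C → rt
Reagents that add atoms: none
Why: Fluoride desilylation frees the phenolate, which opens the epoxide by 5-exo-tet SN2 attack at the secondary carbon with inversion, forming the dihydrofuran and setting (S)-C2.

**Fragment B: iodide 23**

Step 8
Reactants: 14 3-methylbut-2-enoyl chloride
Product: 15 (4R)-4-benzyl-3-(3-methylbut-2-enoyl)-1,3-oxazolidin-2-one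
Conditions: (R)-4-benzyl-1,3-oxazolidin-2-one, n-BuLi, THF, −78 °C; then 14, −78 → 0 °C
Reagents that add atoms: (R)-4-benzyl-1,3-oxazolidin-2-one, O=C1N[C@H](Cc2ccccc2)CO1
Why: N-acylation of the lithiated Evans auxiliary by the acid chloride.

Step 9
Reactants: 15 (4R)-4-benzyl-3-(3-methylbut-2-enoyl)-1,3-oxazolidin-2-one
Product: 17 (4R)-4-benzyl-3-{(2S)-2-[(benzyloxy)methyl]-3-methylbut-3-enoyl}-1,3-oxazolidin-2-one, via sodium dienolate 16 (not isolated)
Conditions: NaN(SiMe3)2, THF, −78 °C; then BnOCH2Cl, −78 → −40 °C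
Reagents that add atoms: benzyl chloromethyl ether, ClCOCc1ccccc1
Why: Evans deconjugative α-alkylation: γ-deprotonation gives the chelated (Z)-dienolate, which is alkylated at the α-carbon on the face opposite the 4-benzyl group, setting the (2S) centre and leaving the isopropenyl group.

Step 10
Reactants: 17 (4R)-4-benzyl-3-{(2S)-2-[(benzyloxy)methyl]-3-methylbut-3-enoyl}-1,3-oxazolidin-2-one
Product: 18 (2R)-2-[(benzyloxy)methyl]-3-methylbut-3-en-1-ol
Conditions: LiBH4, H2O (1 equiv), Et2O, 0 °C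
Reagents that add atoms: none
Why: Chemoselective hydride reduction of the exocyclic imide carbonyl releases the primary alcohol and the recoverable auxiliary without touching the stereocentre (the descriptor changes only through priority rules).

Step 11
Reactants: 18 (2R)-2-[(benzyloxy)methyl]-3-methylbut-3-en-1-ol
Product: 19 ({[(2S)-2-(iodomethyl)-3-methylbut-3-en-1-yl]oxy}methyl)benzene
Conditions: I2, PPh3, imidazole, CH2Cl2, 0 °C → rt
Reagents that add atoms: iodine, II
Why: Appel-type iodination of a primary alcohol through the alkoxyphosphonium ion under neutral conditions.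

Step 12
Reactants: 19 ({[(2S)-2-(iodomethyl)-3-methylbut-3-en-1-yl]oxy}methyl)benzene, 20 2-methylallylmagnesium chloride
Product: 21 ({[(2S)-5-methyl-2-(prop-1-en-2-yl)hex-5-en-1-yl]oxy}methyl)benzene
Conditions: 20 (2 equiv), Li2CuCl4 (5 mol%), THF, −30 → 0 °C
Reagents that add atoms: none
Why: Copper-catalysed Kochi-type sp3–sp3 coupling of the allylic Grignard reagent with the primary iodide builds the 3-methylbut-3-enyl arm (both allyl termini are equivalent) without involving the stereocentre.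

Step 13
Reactants: 21 ({[(2S)-5-methyl-2-(prop-1-en-2-yl)hex-5-en-1-yl]oxy}methyl)benzene
Product: 22 (2S)-5-methyl-2-(prop-1-en-2-yl)hex-5-en-1-ol
Conditions: Na, NH3(l), THF, −78 °C; then NH4Cl
Reagents that add atoms: none
Why: Dissolving-metal (Birch-type) debenzylation cleaves the benzyl ether while isolated 1,1-disubstituted alkenes are not reduced.

Step 14
Reactants: 22 (2S)-5-methyl-2-(prop-1-en-2-yl)hex-5-en-1-ol
Product: 23 (3S)-3-(iodomethyl)-2,6-dimethylhepta-1,6-diene
Conditions: I2, PPh3, imidazole, CH2Cl2, 0 °C → rt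
Reagents that add atoms: iodine, II
Why: Appel-type iodination gives the primary iodide for zinc insertion with the stereocentre untouched.

**Fragment C: aldehyde 27**

Step 15
Reactants: 24 3-bromophenol
Product: 25 1-bromo-3-(prop-2-en-1-yloxy)benzene
Conditions: allyl bromide, K2CO3, acetone, reflux
Reagents that add atoms: allyl bromide, C=CCBr
Why: Williamson etherification installs an allyl ether that survives acid and base and is removed at the end under neutral palladium catalysis.

Step 16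
Reactants: 25 1-bromo-3-(prop-2-en-1-yloxy)benzene
Product: 27 3-(prop-2-en-1-yloxy)benzaldehyde, via aryllithium 26 (not isolated)
Conditions: n-BuLi, THF, −78 °C; DMF; then H2O
Reagents that add atoms: N,N-dimethylformamide, CN(C)C=O
Why: Bromine–lithium exchange followed by Bouveault formylation with DMF.

**Assembly and end game**

Step 17
Reactants: 13 2-[(2S)-5-bromo-4,6-bis(methoxymethoxy)-2,3-dihydro-1-benzofuran-2-yl]propan-2-ol, 23 (3S)-3-(iodomethyl)-2,6-dimethylhepta-1,6-diene
Product: 29 2-{(2S)-4,6-bis(methoxymethoxy)-5-[(2R)-5-methyl-2-(prop-1-en-2-yl)hex-5-en-1-yl]-2,3-dihydro-1-benzofuran-2-yl}propan-2-ol, via alkylzinc iodide 28 (not isolated)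
Conditions: 23, Zn dust (activated by BrCH2CH2Br/Me3SiCl), LiCl, THF, 40 °C; then 13, Pd(OAc)2 (5 mol%), SPhos (10 mol%), THF, 60 °C (2 equiv of 28)
Reagents that add atoms: none
Why: Negishi sp2–sp3 cross-coupling: the bulky biarylphosphine allows oxidative addition into the di-ortho-alkoxy aryl bromide and fast reductive elimination, the free tertiary alcohol is tolerated, and the side-chain stereocentre is not touched (it becomes R only by priority change).

Step 18
Reactants: 29 2-{(2S)-4,6-bis(methoxymethoxy)-5-[(2R)-5-methyl-2-(prop-1-en-2-yl)hex-5-en-1-yl]-2,3-dihydro-1-benzofuran-2-yl}propan-2-ol, 27 3-(prop-2-en-1-yloxy)benzaldehyde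
Product: 31 {(2S)-2-(2-hydroxypropan-2-yl)-4,6-bis(methoxymethoxy)-5-[(2R)-5-methyl-2-(prop-1-en-2-yl)hex-5-en-1-yl]-2,3-dihydro-1-benzofuran-7-yl}[3-(prop-2-en-1-yloxy)phenyl]methanol (both carbinol epimers), via dilithio species 30 (not isolated)
Conditions: n-BuLi (2.3 equiv), TMEDA, THF, −78 → −10 °C; then 27, −78 °C → rt; H2O
Reagents that add atoms: none
Why: Directed ortho-metalation at the only remaining aromatic C–H (flanked by OMOM and the ring oxygen, after deprotonation of the alcohol) followed by 1,2-addition to the aldehyde; the new carbinol centre is removed in the next step.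

Step 19
Reactants: 31 the diaryl carbinol
Product: 32 {(2S)-2-(2-hydroxypropan-2-yl)-4,6-bis(methoxymethoxy)-5-[(2R)-5-methyl-2-(prop-1-en-2-yl)hex-5-en-1-yl]-2,3-dihydro-1-benzofuran-7-yl}[3-(prop-2-en-1-yloxy)phenyl]methanone
Conditions: Dess–Martin periodinane, NaHCO3, CH2Cl2, 0 °C → rt
Reagents that add atoms: none
Why: Dess–Martin oxidation of the secondary benzylic alcohol under buffered conditions leaves the tertiary alcohol, alkenes and acetals untouched.

Step 20
Reactants: 32 the bis-MOM ketone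
Product: 33 {(2S)-4,6-dihydroxy-2-(2-hydroxypropan-2-yl)-5-[(2R)-5-methyl-2-(prop-1-en-2-yl)hex-5-en-1-yl]-2,3-dihydro-1-benzofuran-7-yl}[3-(prop-2-en-1-yloxy)phenyl]methanone
Conditions: 3 M aq HCl, MeOH/THF, 40 °C, stopped at full conversion
Reagents that add atoms: none
Why: Acid-catalysed acetal methanolysis removes both aryl MOM ethers (the one ortho to the carbonyl fastest) under conditions mild enough for the allyl ether, tertiary alcohol and 1,1-disubstituted alkenes.

Step 21
Reactants: 33 the 4,6-diphenol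
Product: 34 {(2S)-6-hydroxy-2-(2-hydroxypropan-2-yl)-4-methoxy-5-[(2R)-5-methyl-2-(prop-1-en-2-yl)hex-5-en-1-yl]-2,3-dihydro-1-benzofuran-7-yl}[3-(prop-2-en-1-yloxy)phenyl]methanone
Conditions: MeI (1.1 equiv), K2CO3 (1.1 equiv), acetone, rt
Reagents that add atoms: iodomethane, CI
Why: Regioselective Williamson methylation: the 6-OH is held in a hydrogen bond to the ortho carbonyl and the tertiary alcohol is not ionised, so only the more acidic 4-OH para to the carbonyl is alkylated.

Step 22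
Reactants: 34 the allyl ether
Product: 35 (3-hydroxyphenyl){(2S)-6-hydroxy-2-(2-hydroxypropan-2-yl)-4-methoxy-5-[(2R)-5-methyl-2-(prop-1-en-2-yl)hex-5-en-1-yl]-2,3-dihydro-1-benzofuran-7-yl}methanone
Conditions: Pd(PPh3)4 (5 mol%), morpholine, THF, rt
Reagents that add atoms: none
Why: Tsuji–Trost deallylation: palladium ionises the aryl allyl ether and morpholine traps the allyl fragment, a neutral unmasking that spares the isopropenyl groups and both stereocentres.

**Compound list**
1 | resorcinol | Oc1cccc(O)c1 | starting material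
2 | 1,3-bis(methoxymethoxy)benzene | COCOc1cccc(OCOC)c1 | intermediate
3 | [2,6-bis(methoxymethoxy)phenyl]lithium | [Li]c1c(OCOC)cccc1OCOC | intermediate
4 | 2-bromo-1,3-bis(methoxymethoxy)benzene | COCOc1cccc(OCOC)c1Br | intermediate
5 | 2-[4-bromo-3,5-bis(methoxymethoxy)phenyl]-4,4,5,5-tetramethyl-1,3,2-dioxaborolane | COCOc1cc(cc(OCOC)c1Br)B1OC(C)(C)C(C)(C)O1 | intermediate
6 | 4-bromo-3,5-bis(methoxymethoxy)phenol | COCOc1cc(O)cc(OCOC)c1Br | intermediate
7 | 1-bromo-3-methylbut-2-ene (prenyl bromide) | CC(C)=CCBr | starting material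
8 | sodium 4-bromo-3,5-bis(methoxymethoxy)phenolate | [Na+].[O-]c1cc(OCOC)c(Br)c(OCOC)c1 | intermediate
9 | 4-bromo-3,5-bis(methoxymethoxy)-2-(3-methylbut-2-en-1-yl)phenol | COCOc1cc(O)c(CC=C(C)C)c(OCOC)c1Br | intermediate
10 | [4-bromo-3,5-bis(methoxymethoxy)-2-(3-methylbut-2-en-1-yl)phenoxy](tert-butyl)dimethylsilane | COCOc1cc(O[Si](C)(C)C(C)(C)C)c(CC=C(C)C)c(OCOC)c1Br | intermediate
11 | (4-bromo-2-{[(2R)-3,3-dimethyloxiran-2-yl]methyl}-3,5-bis(methoxymethoxy)phenoxy)(tert-butyl)dimethylsilane | COCOc1cc(O[Si](C)(C)C(C)(C)C)c(C[C@H]2OC2(C)C)c(OCOC)c1Br | intermediate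
12 | tetrabutylammonium 4-bromo-2-{[(2R)-3,3-dimethyloxiran-2-yl]methyl}-3,5-bis(methoxymethoxy)phenolate | CCCC[N+](CCCC)(CCCC)CCCC.[O-]c1cc(OCOC)c(Br)c(OCOC)c1C[C@H]1OC1(C)C | intermediate
13 | 2-[(2S)-5-bromo-4,6-bis(methoxymethoxy)-2,3-dihydro-1-benzofuran-2-yl]propan-2-ol | Brc1c(OCOC)cc2c(c1OCOC)C[C@@H](C(C)(C)O)O2 | intermediate
14 | 3-methylbut-2-enoyl chloride | CC(C)=CC(Cl)=O | starting material
15 | (4R)-4-benzyl-3-(3-methylbut-2-enoyl)-1,3-oxazolidin-2-one | O=C1OC[C@@H](Cc2ccccc2)N1C(=O)C=C(C)C | intermediate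
16 | sodium (1Z)-1-[(4R)-4-benzyl-2-oxo-1,3-oxazolidin-3-yl]-3-methylbuta-1,3-dien-1-olate | [Na+].[O-]/C(=C\C(C)=C)N1[C@H](Cc2ccccc2)COC1=O | intermediate
17 | (4R)-4-benzyl-3-{(2S)-2-[(benzyloxy)methyl]-3-methylbut-3-enoyl}-1,3-oxazolidin-2-one | O=C1OC[C@@H](Cc2ccccc2)N1C(=O)[C@H](COCc1ccccc1)C(C)=C | intermediate
18 | (2R)-2-[(benzyloxy)methyl]-3-methylbut-3-en-1-ol | OC[C@H](COCc1ccccc1)C(C)=C | intermediate
19 | ({[(2S)-2-(iodomethyl)-3-methylbut-3-en-1-yl]oxy}methyl)benzene | IC[C@H](COCc1ccccc1)C(C)=C | intermediate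
20 | 2-methylallylmagnesium chloride, CH2=C(CH3)CH2MgCl (THF solution) | C=C(C)C[Mg]Cl | starting material
21 | ({[(2S)-5-methyl-2-(prop-1-en-2-yl)hex-5-en-1-yl]oxy}methyl)benzene | C=C(C)CC[C@H](COCc1ccccc1)C(C)=C | intermediate
22 | (2S)-5-methyl-2-(prop-1-en-2-yl)hex-5-en-1-ol | C=C(C)CC[C@H](CO)C(C)=C | intermediate
23 | (3S)-3-(iodomethyl)-2,6-dimethylhepta-1,6-diene | C=C(C)CC[C@H](CI)C(C)=C | intermediate
24 | 3-bromophenol | Oc1cccc(Br)c1 | starting material
25 | 1-bromo-3-(prop-2-en-1-yloxy)benzene | C=CCOc1cccc(Br)c1 | intermediate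
26 | [3-(prop-2-en-1-yloxy)phenyl]lithium | [Li]c1cccc(OCC=C)c1 | intermediate
27 | 3-(prop-2-en-1-yloxy)benzaldehyde | C=CCOc1cccc(C=O)c1 | intermediate
28 | iodo[(2S)-5-methyl-2-(prop-1-en-2-yl)hex-5-en-1-yl]zinc | C=C(C)CC[C@H](C[Zn]I)C(C)=C | intermediate
29 | 2-{(2S)-4,6-bis(methoxymethoxy)-5-[(2R)-5-methyl-2-(prop-1-en-2-yl)hex-5-en-1-yl]-2,3-dihydro-1-benzofuran-2-yl}propan-2-ol | C=C(C)CC[C@H](Cc1c(OCOC)cc2c(c1OCOC)C[C@@H](C(C)(C)O)O2)C(C)=C | intermediate
30 | lithium 2-{(2S)-7-lithio-4,6-bis(methoxymethoxy)-5-[(2R)-5-methyl-2-(prop-1-en-2-yl)hex-5-en-1-yl]-2,3-dihydro-1-benzofuran-2-yl}propan-2-olate | C=C(C)CC[C@H](Cc1c(OCOC)c([Li])c2c(c1OCOC)C[C@@H](C(C)(C)O[Li])O2)C(C)=C | intermediate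
31 | {(2S)-2-(2-hydroxypropan-2-yl)-4,6-bis(methoxymethoxy)-5-[(2R)-5-methyl-2-(prop-1-en-2-yl)hex-5-en-1-yl]-2,3-dihydro-1-benzofuran-7-yl}[3-(prop-2-en-1-yloxy)phenyl]methanol (carbinol epimers) | C=C(C)CC[C@H](Cc1c(OCOC)c(C(O)c3cccc(OCC=C)c3)c2c(c1OCOC)C[C@@H](C(C)(C)O)O2)C(C)=C | intermediate
32 | {(2S)-2-(2-hydroxypropan-2-yl)-4,6-bis(methoxymethoxy)-5-[(2R)-5-methyl-2-(prop-1-en-2-yl)hex-5-en-1-yl]-2,3-dihydro-1-benzofuran-7-yl}[3-(prop-2-en-1-yloxy)phenyl]methanone | C=C(C)CC[C@H](Cc1c(OCOC)c(C(=O)c3cccc(OCC=C)c3)c2c(c1OCOC)C[C@@H](C(C)(C)O)O2)C(C)=C | intermediate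
33 | {(2S)-4,6-dihydroxy-2-(2-hydroxypropan-2-yl)-5-[(2R)-5-methyl-2-(prop-1-en-2-yl)hex-5-en-1-yl]-2,3-dihydro-1-benzofuran-7-yl}[3-(prop-2-en-1-yloxy)phenyl]methanone | C=C(C)CC[C@H](Cc1c(O)c(C(=O)c3cccc(OCC=C)c3)c2c(c1O)C[C@@H](C(C)(C)O)O2)C(C)=C | intermediate
34 | {(2S)-6-hydroxy-2-(2-hydroxypropan-2-yl)-4-methoxy-5-[(2R)-5-methyl-2-(prop-1-en-2-yl)hex-5-en-1-yl]-2,3-dihydro-1-benzofuran-7-yl}[3-(prop-2-en-1-yloxy)phenyl]methanone | C=C(C)CC[C@H](Cc1c(O)c(C(=O)c3cccc(OCC=C)c3)c2c(c1OC)C[C@@H](C(C)(C)O)O2)C(C)=C | intermediate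
35 | (3-hydroxyphenyl){(2S)-6-hydroxy-2-(2-hydroxypropan-2-yl)-4-methoxy-5-[(2R)-5-methyl-2-(prop-1-en-2-yl)hex-5-en-1-yl]-2,3-dihydro-1-benzofuran-7-yl}methanone | C=C(C)CC[C@H](Cc1c(O)c(C(=O)c2cccc(O)c2)c2c(c1OC)C[C@@H](C(C)(C)O)O2)C(=C)C | target

**Totals**
Total step count: 22 (7 for fragment A, 7 for fragment B, 2 for fragment C, 6 for assembly and end game).
Longest linear sequence: 13 steps (steps 1–7 then 17–22; the branch through steps 8–14 then 17–22 is equally long).

**Three steps most likely to fail**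

Step 4 (ortho-C-prenylation; O-alkylation and double alkylation compete). The fallback sets out from 6 and returns at 9. Phenol 6 is O-alkylated with 3-chloro-3-methylbut-1-yne (DBU, CuCl2 cat., MeCN, 0 °C) to the propargyl ether 2-bromo-1,3-bis(methoxymethoxy)-5-[(2-methylbut-3-yn-2-yl)oxy]benzene F1. Semihydrogenation (H2, Pd on CaCO3 poisoned with Pb(OAc)2, quinoline, EtOAc) gives the 1,1-dimethylallyl ether 2-bromo-1,3-bis(methoxymethoxy)-5-[(2-methylbut-3-en-2-yl)oxy]benzene F2. Heating F2 in N,N-diethylaniline at 130 °C brings about an aromatic Claisen rearrangement, which with the para position blocked delivers the 3-methylbut-2-enyl group to the ortho carbon and gives 9.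

Step 17 (Negishi coupling of a di-ortho-alkoxy aryl bromide with a β-branched homoallylic zinc reagent; slow oxidative addition and β-hydride loss are the dangers). The fallback reverses the polarity, sets out from 13 and 23 and returns at 29. Bromide 13 is deprotonated with MeLi (1 equiv) and exchanged with t-BuLi (2.1 equiv) in THF at −78 °C to give lithium 2-[(2S)-5-lithio-4,6-bis(methoxymethoxy)-2,3-dihydro-1-benzofuran-2-yl]propan-2-olate F3, an aryllithium held by both flanking OMOM groups. F3 is alkylated by SN2 with iodide 23 in THF/DMPU (−78 → 0 °C) and gives 29 after aqueous work-up.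

Step 20 (Brønsted-acid MOM removal; the freed ortho phenols can add to the protonated isopropenyl group to form a chroman, or methanol can add to the alkenes). The fallback drops protic acid, sets out from 32 and returns at 33. TMSOTf with 2,2′-bipyridyl in MeCN at 0 °C converts both aryl MOM ethers into aryl silyl ethers and silylates the tertiary alcohol, giving {(2S)-5-[(2R)-5-methyl-2-(prop-1-en-2-yl)hex-5-en-1-yl]-4,6-bis[(trimethylsilyl)oxy]-2-{2-[(trimethylsilyl)oxy]propan-2-yl}-2,3-dihydro-1-benzofuran-7-yl}[3-(prop-2-en-1-yloxy)phenyl]methanone F4. Methanolysis with K2CO3 in MeOH at 0 °C then removes the three silyl groups under basic conditions and gives 33.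

**Further compounds**
F1 | step 4 | 2-bromo-1,3-bis(methoxymethoxy)-5-[(2-methylbut-3-yn-2-yl)oxy]benzene | COCOc1cc(OC(C)(C)C#C)cc(OCOC)c1Br
F2 | step 4 | 2-bromo-1,3-bis(methoxymethoxy)-5-[(2-methylbut-3-en-2-yl)oxy]benzene | COCOc1cc(OC(C)(C)C=C)cc(OCOC)c1Br
F3 | step 17 | lithium 2-[(2S)-5-lithio-4,6-bis(methoxymethoxy)-2,3-dihydro-1-benzofuran-2-yl]propan-2-olate | [Li]c1c(OCOC)cc2c(c1OCOC)C[C@@H](C(C)(C)O[Li])O2
F4 | step 20 | {(2S)-5-[(2R)-5-methyl-2-(prop-1-en-2-yl)hex-5-en-1-yl]-4,6-bis[(trimethylsilyl)oxy]-2-{2-[(trimethylsilyl)oxy]propan-2-yl}-2,3-dihydro-1-benzofuran-7-yl}[3-(prop-2-en-1-yloxy)phenyl]methanone | C=C(C)CC[C@H](Cc1c(O[Si](C)(C)C)c(C(=O)c3cccc(OCC=C)c3)c2c(c1O[Si](C)(C)C)C[C@@H](C(C)(C)O[Si](C)(C)C)O2)C(C)=C
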